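The readings come from a simulation from invented constants; noise was put on by code.

90.9% of the charge goes in as starting material, and the asked share depends on how much of that is left, so I work with the fraction left and not with the fraction made.

common to all: starting material 0.10 M
- ash: other conformer 0.10 equiv; protic impurity 0.030 M; catalyst 2.5 mol%; run made earlier
- alder: other conformer 0.10 equiv; protic impurity 0.030 M; catalyst 3.8 mol%; run made earlier
- flask: other conformer 0.100 equiv; protic impurity 0.0300 M; catalyst 5 mol%; time 6.0 h

| run | time / h | starting material / % | isomer of the product / % | target / % | other conformer / % | over-reaction product / % |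
|---|---|---|---|---|---|---|
| ash | 0.667 | 83.5 | 3.7 | 2.4 | 0.6 | 0.3 |
| ash | 2.00 | 69.0 | 4.5 | 7.6 | 0.3 | 1.7 |
| ash | 3.00 | 61.1 | 5.9 | 8.5 | 0.5 | 1.9 |
| ash | 5.00 | 51.4 | 7.3 | 12.8 | 0.6 | 3.2 |
| ash | 8.00 | 42.1 | 8.6 | 13.8 | 0.4 | 7.0 |
| alder | 0.667 | 81.8 | 5.1 | 4.1 | 0 | 0 |
| alder | 2.00 | 63.2 | 7.0 | 10.1 | 0.1 | 1.6 |
| alder | 3.00 | 55.6 | 7.1 | 13.7 | 0.1 | 2.6 |
| alder | 5.00 | 44.4 | 8.2 | 18.1 | 0.9 | 5.2 |
| alder | 8.00 | 32.0 | 11.0 | 19.4 | 0.6 | 11.4 |

(standard deviation of a reading: 0.5 percentage points)

- the species in which most of what was charged as starting material and other conformer together, at 6.0 h sits (other conformer / target / over-reaction product / starting material / isomer of the product)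
- the largest share itself, whichever of these holds it, in percent of the starting material and other conformer together charged

I read the two runs side by side in the rows at 5.00 h and 8.00 h. For each run I take the natural logarithm of the share charged over the share read, then go between those rows to the asked time. The ash run stands at 0.637 and the alder run at 0.826. The recipes differ in catalyst, so I lay this read gap of 0.189 to the step from 2.5 mol% to 3.8 mol%.

I assume a pseudo-first-order catalyst path, whose part of the logarithm grows in a straight line with loading, though two runs cannot test that line. At 5 mol% the catalyst part is 0.727, and the part that stays when the line is run back to no catalyst is 0.273. Together they give 1.00. I call this the depth, the natural logarithm of the share charged over the share left. My reckoning therefore leaves 33.4% of starting material.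

The forecast, reckoned through an apparent catalyst order, says starting material at 33%: “Starting material therefore remains the largest share”.

The flask gives starting material at 33.2%, more than target at 22.4%, which is a depth of 1.01.

    starting material ⇌ other conformer (K = 0.00690, k = 0.0380 h⁻¹)
    starting material + catalyst → catalyst + target (k = 19.0 M⁻¹ h⁻¹)
    catalyst + other conformer → catalyst + isomer of the product (k = 1100 M⁻¹ h⁻¹)
    starting material + protic impurity → quenched substrate (k = 6.60 M⁻¹ h⁻¹)
    target → over-reaction product (k = 0.0990 h⁻¹)

A neighbouring flask gives another answer. It charges 0.40 M of starting material at the same loadings, so its catalyst concentration is 4.00 times that of the flask. Scaling the catalyst part of the depth by that factor and keeping the other part as it stands gives a depth of 3.18, so I reckon 3.77% of starting material left. The neighbouring flask holds 7.18%, and its largest share has passed to target at 48.9%.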